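Leave the flask closed. It holds D, Q, J and Z, and the next person at the bench needs to know how much L stands in it at the times asked.

| setting | dusk | winter | flask |
|---|---|---|---|
| D | 0.10 M | 0.15 M | 0.20 M |
| Q | 0.21 M | 0.21 M | 0.210 M |
| J | 0.19 M | 0.19 M | 0.190 M |
| Z | 0.040 M | 0.040 M | 0.0400 M |
| remark | run made earlier | run made earlier |  |
| time |  |  | 50 min |

| run | time / min | L / % | D / % |
|---|---|---|---|
| dusk | 15.0 | 23.7 | 73.3 |
| dusk | 30.0 | 44.6 | 52.3 |
| dusk | 50.0 | 57.6 | 34.7 |
| dusk | 60.0 | 64.3 | 26.7 |
| winter | 8.00 | 12.7 | 85.4 |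
| winter | 20.0 | 31.4 | 63.6 |
| winter | 40.0 | 50.5 | 39.5 |
| winter | 60.0 | 61.7 | 27.2 |

(standard deviation of a reading: 1 percentage point)

- amount of L in percent of the D charged, at 2.5 min, 12 min and 50 min

- what was read earlier has a scatter of 1 percentage point, one standard deviation

I start with D. In the dusk run it falls to 26.7% in 60.0 min, a first-order constant k of 0.0220 min⁻¹. The winter run, with more D charged, gives 0.0217 min⁻¹, about the same, so I use k for this flask.

I assume that whatever follows the loss of D keeps pace with it, and I carry one quantity: the share f, the L formed per D gone, which is a selectivity. At 60.0 min it reads 87.7% in dusk and 84.8% in winter. That fall with charge is close to the scatter, but I continue it in equal steps to 81.8% for this flask.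

With L = f(1 − exp(−kt)), I expect 4.38%, 19.0% and 54.6%. The forecast, which sees “a side path that gets slightly worse with concentration”, gives 4.5%, 19.5% and 55%, the last slightly above mine.

The flask gives 4.10%, 19.9% and 55.9%.

    D → G (k = 0.0220 min⁻¹)
    Q + Z → X (k = 0.780 L mol⁻¹ min⁻¹)
    J + G → E (k = 1.30 L mol⁻¹ min⁻¹)
    Q + G → L (k = 12.0 L mol⁻¹ min⁻¹)

In this flask at 18.4 min, G is made and used in the ratio 1.00, and the step Q + G to L uses G at 5.9 times the rate of the step J + G to E, so that at that moment 85.5% of the G used goes to L. Against the 81.8% I carried, this flask at 50.0 min holds D at 33.3% and L at 55.9%, a share f of 83.8%.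

(The earlier runs and the new flask were computed with made-up constants.)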